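The oxolane (O1, C2 aryl, C3 CH2OH, C4 benzyl, C5) is disconnected at the exocyclic ArCH2–C4 bond. The cis C3/C4 pair of this ring is a trans pair in the isomeric γ-lactone ring built from C5 (as C=O), C4, C3, the hydroxymethyl carbon and its oxygen. The key step exploits this. A lithiated 3,4,5-trimethoxybenzaldehyde dithioacetal adds to a (5S)-menthyloxybutenolide, and the resulting enolate, carrying the whole trimethoxyphenyl half, is benzylated by 3,4-dimethoxybenzyl bromide. One flask forms two C–C bonds and both ring stereocentres from one acetal centre. Unmasking, reduction and acid-induced ring closure through O1–C2 then transpose the lactone into the oxolane.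

Key step: step 3

Remark on the chemistry: 5-hydroxy-2(5H)-furanone, (+)-menthol and 3,4-dimethoxybenzyl bromide (labile, used fresh) are taken as commercial. The target is the (2R,3S,4S)-oxolane, 2,3-trans and 3,4-cis.

Step 1
Reactants: 1 3,4,5-trimethoxybenzaldehyde; 2 thiophenol (2 equiv)
Product: 3 3,4,5-trimethoxybenzaldehyde bis(phenylthio)acetal
Conditions: BF3·OEt2 (cat.), CH2Cl2, 0 °C to rt
Reagents that add atoms: none
Why: Lewis-acid-catalysed dithioacetalisation of an aromatic aldehyde is reliable and turns the formyl carbon into an acyl-anion equivalent whose C–H is acidified by two sulfur atoms and the aryl ring; no stereocentre is formed.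

Step 2
Reactants: 4 5-hydroxy-2(5H)-furanone (racemic pseudo-acid); 5 (+)-menthol, (1S,2R,5S)
Product: 6 (5S)-5-[(1S,2R,5S)-menthyloxy]-2(5H)-furanone
Conditions: p-TsOH (cat.), toluene, Dean–Stark reflux; crystallisation from petroleum ether, mother liquor re-equilibrated with the acid and crystallised again
Reagents that add atoms: none
Why: Acid-catalysed acetalisation of the pseudo-acid gives both C5 epimers, which interconvert under the acid, and the (5S)-epimer, the mirror image of the well-crystallising (5R)-(−)-menthyl compound, should be collected by crystallisation, so C5 is set by a crystallisation-driven separation with recycling.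

Step 3
Reactants: 3 3,4,5-trimethoxybenzaldehyde bis(phenylthio)acetal; 6 (5S)-5-[(1S,2R,5S)-menthyloxy]-2(5H)-furanone; 7 3,4-dimethoxybenzyl bromide
Product: 10 (3S,4S,5S)-3-(3,4-dimethoxybenzyl)-4-[bis(phenylthio)(3,4,5-trimethoxyphenyl)methyl]-5-[(1S,2R,5S)-menthyloxy]dihydrofuran-2(3H)-one, via lithiated dithioacetal 8 (not isolated), via lithium lactone enolate 9 (not isolated)
Conditions: 3, n-BuLi, THF, −78 °C; 6, −78 °C; then 7, DMPU, −78 to −20 °C; aq NH4Cl
Reagents that add atoms: n-butyllithium, [Li]CCCC (lithium of 8 and 9 only; no atom of it stays in 10)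
Why: n-BuLi deprotonates 3 to the soft carbanion 8, which adds 1,4 to butenolide 6; the lithium enolate 9 so formed, which already holds the trimethoxyphenyl carbon, the four lactone carbons and the auxiliary, is then C-benzylated by 7 in an SN2 reaction that forms the ArCH2–C3(lactone) bond, the later ArCH2–C4 bond of the oxolane. The closest known reaction type is the tandem (three-component) conjugate addition–enolate alkylation of lithiated aryl dithioacetals, γ-alkoxybutenolides and benzylic halides used for dibenzylbutyrolactone lignans. No ring is closed; the lactone serves as a temporary five-membered template that is opened in step 5. Lactone C4 is set by attack of 8 on the butenolide face anti to the C5 menthyloxy group, and lactone C3 by approach of 7 to the enolate face anti to the very bulky C4 bis(phenylthio)arylmethyl group, so the single acetal centre is relayed to a 3,4-trans pair that becomes the 3,4-cis pair of the oxolane once the ring is re-closed through the other oxygen. The step needs 1,4- over 1,2-addition, secured by the delocalised sulfur-stabilised carbanion at −78 °C, and alkylation faster than retro-Michael loss of 8 or proton exchange, secured by the reactive electron-rich benzylic bromide, DMPU as cosolvent and a low temperature.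

Step 4
Reactants: 10 the tandem adduct
Product: 11 (3S,4S,5S)-3-(3,4-dimethoxybenzyl)-5-[(1S,2R,5S)-menthyloxy]-4-(3,4,5-trimethoxybenzoyl)dihydrofuran-2(3H)-one
Conditions: HgO (red), BF3·OEt2 (promoter), THF–H2O, rt
Reagents that add atoms: water, O
Why: Thiophilic mercury(II)-assisted dithioacetal hydrolysis runs through the aryl-stabilised thionium ion under conditions the acyloxy acetal and the aryl methyl ethers should tolerate, and C4, now alpha to the ketone, already sits in the thermodynamically preferred all-trans arrangement and should not be scrambled.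

Step 5
Reactants: 11 the keto lactone acetal
Product: 12 (2S,3S)-3-(3,4-dimethoxybenzyl)-2-[hydroxy(3,4,5-trimethoxyphenyl)methyl]butane-1,4-diol (both carbinol epimers)
Conditions: LiAlH4 (excess), THF, 0 °C to reflux; H2O/aq NaOH work-up
Reagents that add atoms: none
Why: Exhaustive hydride reduction takes the ketone to the carbinol and opens the lactone, whereupon the released hemiacetal alkoxide expels menthoxide and the resulting aldehyde is reduced as well, so the acetal carbon becomes the hydroxymethyl carbon while the two backbone stereocentres are untouched and the new carbinol centre may be a mixture because step 6 erases it.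

Step 6
Reactants: 12 the triol
Product: 13 [(2R,3S,4S)-4-(3,4-dimethoxybenzyl)-2-(3,4,5-trimethoxyphenyl)oxolan-3-yl]methanol (target)
Conditions: CSA (cat.), CH2Cl2, 0 °C; Et3N quench as soon as 12 is consumed
Reagents that add atoms: none
Why: Acid-catalysed SN1 cyclodehydration converges both carbinol epimers on one planar 3,4,5-trimethoxybenzyl cation that only the hydroxyl on the benzyl-bearing carbon can capture in a five-membered closure (the other would give an oxetane), and C2 is set trans to the C3 hydroxymethyl group by avoidance of 1,2-strain in the closing envelope and by the reversibility of the closure.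

Compound list
1 | 3,4,5-trimethoxybenzaldehyde | COc1cc(C=O)cc(OC)c1OC | starting material
2 | thiophenol | Sc1ccccc1 | starting material
3 | 3,4,5-trimethoxybenzaldehyde bis(phenylthio)acetal | COc1cc(C(Sc2ccccc2)Sc2ccccc2)cc(OC)c1OC | intermediate
4 | 5-hydroxy-2(5H)-furanone (racemic) | OC1OC(=O)C=C1 | starting material
5 | (+)-menthol, (1S,2R,5S)-2-isopropyl-5-methylcyclohexanol | CC(C)[C@H]1CC[C@H](C)C[C@@H]1O | starting material
6 | (5S)-5-[(1S,2R,5S)-menthyloxy]-2(5H)-furanone | CC(C)[C@H]1CC[C@H](C)C[C@@H]1O[C@H]2OC(=O)C=C2 | intermediate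
7 | 3,4-dimethoxybenzyl bromide | COc1ccc(CBr)cc1OC | starting material
8 | bis(phenylthio)(3,4,5-trimethoxyphenyl)methyllithium | [Li]C(Sc1ccccc1)(Sc1ccccc1)c1cc(OC)c(OC)c(OC)c1 | intermediate (not isolated)
9 | lithium enolate of the (4S,5S) conjugate adduct, side chain anti to menthyloxy | CC(C)[C@H]1CC[C@H](C)C[C@@H]1O[C@H]2OC(O[Li])=C[C@@H]2C(Sc3ccccc3)(Sc3ccccc3)c3cc(OC)c(OC)c(OC)c3 | intermediate (not isolated)
10 | (3S,4S,5S)-3-(3,4-dimethoxybenzyl)-4-[bis(phenylthio)(3,4,5-trimethoxyphenyl)methyl]-5-[(1S,2R,5S)-menthyloxy]dihydrofuran-2(3H)-one, all-trans | CC(C)[C@H]1CC[C@H](C)C[C@@H]1O[C@H]2OC(=O)[C@@H](Cc3ccc(OC)c(OC)c3)[C@@H]2C(Sc3ccccc3)(Sc3ccccc3)c3cc(OC)c(OC)c(OC)c3 | intermediate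
11 | (3S,4S,5S)-3-(3,4-dimethoxybenzyl)-5-[(1S,2R,5S)-menthyloxy]-4-(3,4,5-trimethoxybenzoyl)dihydrofuran-2(3H)-one | CC(C)[C@H]1CC[C@H](C)C[C@@H]1O[C@H]2OC(=O)[C@@H](Cc3ccc(OC)c(OC)c3)[C@@H]2C(=O)c3cc(OC)c(OC)c(OC)c3 | intermediate
12 | (2S,3S)-3-(3,4-dimethoxybenzyl)-2-[hydroxy(3,4,5-trimethoxyphenyl)methyl]butane-1,4-diol, carbinol centre undefined | COc1ccc(C[C@H](CO)[C@@H](CO)C(O)c2cc(OC)c(OC)c(OC)c2)cc1OC | intermediate
13 | [(2R,3S,4S)-4-(3,4-dimethoxybenzyl)-2-(3,4,5-trimethoxyphenyl)oxolan-3-yl]methanol | COc1ccc(C[C@@H]2CO[C@@H](c3cc(OC)c(OC)c(OC)c3)[C@@H]2CO)cc1OC | target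

Total step count: 6. Longest linear sequence: 5 steps (step 1 or step 2, then steps 3, 4, 5, 6).

Steps most likely to fail

1. Step 3. The conjugate addition may reverse while the enolate waits for the slower SN2 step, and proton exchange between enolate and product may lead to double benzylation.
   - The fallback exchanges the roles of the two aryl units. The same ArCH2–C bond is then made by the conjugate addition itself, and the enolate is consumed by a fast aldol reaction.
   - It sets out from 6 and comes back to the route at 12.
   - 3,4-Dimethoxybenzaldehyde and 2 (BF3·OEt2, CH2Cl2) should give 3,4-dimethoxybenzaldehyde bis(phenylthio)acetal F1.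
   - Its lithio derivative (n-BuLi, THF, −78 °C) should add to 6 anti to the menthyloxy group. Quenching the enolate at −78 °C with aldehyde 1 should give the all-trans tandem aldol adduct F2.
   - Deactivated Raney nickel in EtOH should remove both phenylthio groups to give the hydroxy lactone acetal F3.
   - LiAlH4 in THF should reduce F3 to 12.

2. Step 6. The benzylic position may ionise further, so that the cation is captured by the electron-rich dimethoxyphenyl ring in a Friedel–Crafts closure. Facial selection at C2 may also be poor.
   - The fallback replaces the acid-catalysed closure by a closure under non-acidic conditions, in which the ether cannot re-ionise once formed.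
   - It sets out from 12 and comes back at 13.
   - TBSCl and imidazole in CH2Cl2 at 0 °C should silylate only the two primary hydroxyls to give the bis(TBS) ether F4.
   - MsCl, Et3N and LiCl at −20 °C should convert the remaining benzylic alcohol into the benzylic chloride F5.
   - TBAF in THF should free both primary oxygens, of which only the one on the benzyl-bearing carbon can displace the chloride in a five-membered closure.
   - The labile chloride epimers should interconvert by chloride exchange, and the closure to the 2,3-trans ring should be the faster one.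

3. Step 4. The menthyl acetal may be lost, or an oxygen on the carbon beta to the new ketone may be eliminated, under the Lewis-acidic thiophile.
   - The fallback changes the order of events so that the acetal is gone before the ketone is unmasked.
   - It sets out from 10 and comes back at 12.
   - LiAlH4 in THF should reduce 10 to the dithioacetal diol F6.
   - HgO and BF3·OEt2 in aqueous THF should unmask it to the keto diol F7, which should rest largely as its cyclic hemiketal and thereby be shielded from elimination.
   - NaBH4 in MeOH at 0 °C should reduce F7 through its open form to 12.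

Further compounds
F1 | step 3 | 3,4-dimethoxybenzaldehyde bis(phenylthio)acetal | COc1ccc(C(Sc2ccccc2)Sc2ccccc2)cc1OC
F2 | step 3 | (3R,4S,5S)-4-[(3,4-dimethoxyphenyl)bis(phenylthio)methyl]-3-[hydroxy(3,4,5-trimethoxyphenyl)methyl]-5-[(1S,2R,5S)-menthyloxy]dihydrofuran-2(3H)-one, carbinol centre undefined | CC(C)[C@H]1CC[C@H](C)C[C@@H]1O[C@H]2OC(=O)[C@@H](C(O)c3cc(OC)c(OC)c(OC)c3)[C@@H]2C(Sc3ccccc3)(Sc3ccccc3)c3ccc(OC)c(OC)c3
F3 | step 3 | (3R,4S,5S)-4-(3,4-dimethoxybenzyl)-3-[hydroxy(3,4,5-trimethoxyphenyl)methyl]-5-[(1S,2R,5S)-menthyloxy]dihydrofuran-2(3H)-one, carbinol centre undefined | CC(C)[C@H]1CC[C@H](C)C[C@@H]1O[C@H]2OC(=O)[C@@H](C(O)c3cc(OC)c(OC)c(OC)c3)[C@@H]2Cc3ccc(OC)c(OC)c3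
F4 | step 6 | 1,4-bis(tert-butyldimethylsilyl) ether of 12 | COc1ccc(C[C@H](CO[Si](C)(C)C(C)(C)C)[C@@H](CO[Si](C)(C)C(C)(C)C)C(O)c2cc(OC)c(OC)c(OC)c2)cc1OC
F5 | step 6 | benzylic chloride derived from F4, chloride-bearing centre undefined | COc1ccc(C[C@H](CO[Si](C)(C)C(C)(C)C)[C@@H](CO[Si](C)(C)C(C)(C)C)C(Cl)c2cc(OC)c(OC)c(OC)c2)cc1OC
F6 | step 4 | (2S,3S)-2-[bis(phenylthio)(3,4,5-trimethoxyphenyl)methyl]-3-(3,4-dimethoxybenzyl)butane-1,4-diol | COc1ccc(C[C@H](CO)[C@@H](CO)C(Sc2ccccc2)(Sc2ccccc2)c2cc(OC)c(OC)c(OC)c2)cc1OC
F7 | step 4 | (2S,3S)-3-(3,4-dimethoxybenzyl)-4-hydroxy-2-(hydroxymethyl)-1-(3,4,5-trimethoxyphenyl)butan-1-one (open form of the hemiketal) | COc1ccc(C[C@H](CO)[C@@H](CO)C(=O)c2cc(OC)c(OC)c(OC)c2)cc1OC
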